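The route is convergent: a perhydro-1-benzoxepine iodide and a hydroazulenone vinylogous ester are joined at the enone β-carbon by a Stork–Danheiser addition. Everything rests on disconnecting the oxepane (1-benzoxepine numbering) at C5–C5a and at C2–C3. The key step exploits the fact that the quaternary ring-fusion carbon C5a lies α to the oxygen-bearing fusion carbon C9a: with C9a as a ketone, its regiodefined silyl enol ether adds to acrolein (C5–C5a, trans to the C6 substituent), and the liberated aldehyde is olefinated in the same flask by an isopropylidene ylide (C2=C3). The precursor is a cyclohexanone silyl enol ether; the homoprenyl ketone formed is later closed to the oxepane by epoxide opening at C2.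

Key step: step 4

Assumption: (S)-(+)-linalool of high enantiomeric purity is taken as a commercial starting material.

Step 1
Reactants: 1 1,4-dioxaspiro[4.5]dec-6-en-8-one
Product: 2 7-iodo-1,4-dioxaspiro[4.5]dec-6-en-8-one
Conditions: I2, pyridine, CH2Cl2, 0 °C to rt
Reagents that add atoms: iodine, II
Why: Pyridine-mediated α-iodination of a cyclohexenone (addition–elimination, Johnson iodination) should leave the ketal untouched; no stereocenter is formed.

Step 2
Reactants: 2 7-iodo-1,4-dioxaspiro[4.5]dec-6-en-8-one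
Product: 3 7-methyl-1,4-dioxaspiro[4.5]dec-6-en-8-one
Conditions: MeB(OH)2, PdCl2(dppf) (5 mol %), K3PO4, dioxane/H2O, 80 °C
Reagents that add atoms: methylboronic acid, CB(O)O
Why: Suzuki–Miyaura methylation of an α-iodoenone is an established way to place an α-methyl group on an enone; no stereocenter is formed.

Step 3
Reactants: 3 7-methyl-1,4-dioxaspiro[4.5]dec-6-en-8-one
Product: 4 (6R)-6-ethenyl-7-methyl-8-(trimethylsilyloxy)-1,4-dioxaspiro[4.5]dec-7-ene
Conditions: CH2=CHMgBr, CuBr·SMe2 (5 mol %), Josiphos-type ligand, Me3SiCl, t-BuOMe/THF, −78 °C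
Reagents that add atoms: vinylmagnesium bromide, C=C[Mg]Br; chlorotrimethylsilane, C[Si](C)(C)Cl
Why: Copper-catalysed asymmetric conjugate addition of a Grignard reagent to an α-methyl cyclohexenone with silyl trapping of the enolate should set C6 by ligand control (the ligand enantiomer is chosen to give 6R) and fix the enolate regiochemistry at C7.

Step 4
Reactants: 4 (6R)-6-ethenyl-7-methyl-8-(trimethylsilyloxy)-1,4-dioxaspiro[4.5]dec-7-ene; 5 acrolein; 6 isopropyltriphenylphosphonium iodide
Product: 8 (6R,7R)-6-ethenyl-7-methyl-7-(4-methylpent-3-en-1-yl)-1,4-dioxaspiro[4.5]decan-8-one, via keto aldehyde 7 (not isolated)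
Conditions: 5, BF3·OEt2 (0.3 equiv), i-PrOH, MeNO2/CH2Cl2, −78 °C; then Ph3P=CMe2 (from 6, n-BuLi, THF), −78 °C to rt
Reagents that add atoms: none
Why: BF3-activated acrolein should be attacked at its β-carbon by C7 of the tetrasubstituted silyl enol ether (Mukaiyama–Michael addition), isopropanol taking up the silyl group so that keto aldehyde 7 is released, and the non-stabilised ylide added cold then converts the aldehyde carbon into the isopropylidene terminus (Wittig olefination). The closest known reaction types are the Lewis acid/alcohol-promoted Michael addition of 2-methyl-1-silyloxycyclohexenes to enals and the chemoselective Wittig olefination of keto aldehydes. No ring is closed in this step. The one new stereocenter, quaternary C7 (the later C5a), is controlled by the neighbouring C6 vinyl group, which sits pseudoaxial in the enol ether half-chair because of allylic strain with the C7 methyl and shields one face, so acrolein should enter trans to it. The step needs C- over O-attack and 1,4- over 1,2-addition (soft silyl enol ether with a Lewis acid), survival of the dioxolane (low temperature, substoichiometric BF3) and aldehyde over ketone selectivity in the olefination (the C8 ketone is flanked by the new quaternary carbon).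

Step 5
Reactants: 8 (6R,7R)-6-ethenyl-7-methyl-7-(4-methylpent-3-en-1-yl)-1,4-dioxaspiro[4.5]decan-8-one
Product: 9 (6R,7R,8R)-6-ethenyl-7-methyl-7-(4-methylpent-3-en-1-yl)-1,4-dioxaspiro[4.5]decan-8-ol
Conditions: NaBH4, MeOH, 0 °C
Reagents that add atoms: none
Why: In the chair with the vinyl and homoprenyl groups equatorial and the C7 methyl axial, borohydride reduction by axial attack anti to that methyl should give the equatorial 8R alcohol, cis to the methyl and trans to the side chain.

Step 6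
Reactants: 9 (6R,7R,8R)-6-ethenyl-7-methyl-7-(4-methylpent-3-en-1-yl)-1,4-dioxaspiro[4.5]decan-8-ol
Product: 10 (6R,7R,8R)-7-{2-[(2R)-3,3-dimethyloxiran-2-yl]ethyl}-6-ethenyl-7-methyl-1,4-dioxaspiro[4.5]decan-8-ol
Conditions: Shi ketone (D-fructose-derived, 30 mol %), Oxone, K2CO3, Bu4NHSO4, MeCN/CH2(OMe)2/aq. buffer, 0 °C
Reagents that add atoms: Oxone (potassium peroxymonosulfate), [K+].[O-]S(=O)(=O)OO
Why: Shi asymmetric epoxidation of the trisubstituted alkene should give the (R)-epoxide by reagent control, and the monosubstituted vinyl group is far less reactive towards the dioxirane.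

Step 7
Reactants: 10 (6R,7R,8R)-7-{2-[(2R)-3,3-dimethyloxiran-2-yl]ethyl}-6-ethenyl-7-methyl-1,4-dioxaspiro[4.5]decan-8-ol
Product: 12 (3R,5aR,6R,9aR)-6-ethenyl-3-hydroxy-2,2,5a-trimethyloctahydro-1-benzoxepin-7(2H)-one, via oxepane ketal 11 (not isolated)
Conditions: CSA (10 mol %), CH2Cl2, 0 °C; then acetone/H2O, 40 °C
Reagents that add atoms: water, O
Why: Acid-catalysed hydroxy-epoxide cyclisation in the 7-endo mode should have the equatorial C8 hydroxyl open the epoxide at its tertiary carbon, leaving the carbinol carbon R and giving the trans-fused oxepane, after which aqueous acetone hydrolyses the dioxolane.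

Step 8
Reactants: 12 (3R,5aR,6R,9aR)-6-ethenyl-3-hydroxy-2,2,5a-trimethyloctahydro-1-benzoxepin-7(2H)-one
Product: 13 (3R,5aR,6R,7S,9aR)-6-ethenyl-2,2,5a,7-tetramethyldecahydro-1-benzoxepine-3,7-diol
Conditions: MeLi, CeCl3, THF, −78 °C
Reagents that add atoms: methyllithium, [Li]C
Why: Organocerium 1,2-addition (low basicity, so the α-vinyl ketone is not enolised) should occur by equatorial attack because the axial path is blocked by the syn-axial C5a methyl, giving the axial 7S hydroxyl.

Step 9
Reactants: 13 (3R,5aR,6R,7S,9aR)-6-ethenyl-2,2,5a,7-tetramethyldecahydro-1-benzoxepine-3,7-diol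
Product: 14 (3R,5aR,6R,7S,9aR)-6-ethenyl-2,2,5a,7-tetramethyl-3,7-bis(triethylsilyloxy)decahydro-1-benzoxepine
Conditions: Et3SiOTf, 2,6-lutidine, CH2Cl2, 0 °C to rt
Reagents that add atoms: triethylsilyl trifluoromethanesulfonate, CC[Si](CC)(CC)OS(=O)(=O)C(F)(F)F
Why: Silylation with a silyl triflate and 2,6-lutidine should protect both the secondary and the hindered tertiary alcohol without touching any stereocenter.

Step 10
Reactants: 14 (3R,5aR,6R,7S,9aR)-6-ethenyl-2,2,5a,7-tetramethyl-3,7-bis(triethylsilyloxy)decahydro-1-benzoxepine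
Product: 15 (3R,5aR,6R,7S,9aR)-6-(2-iodoethyl)-2,2,5a,7-tetramethyl-3,7-bis(triethylsilyloxy)decahydro-1-benzoxepine
Conditions: Cp2Zr(H)Cl, THF, rt; then I2, 0 °C
Reagents that add atoms: iodine, II
Why: Schwartz hydrozirconation places zirconium on the terminal carbon of the vinyl group and iodinolysis of the C–Zr bond should give the primary iodide.

Step 11
Reactants: 16 (S)-linalool
Product: 17 (3S)-3,7-dimethylocta-1,6-dien-3-yl 2-methylpropanoate
Conditions: n-BuLi, THF, −78 °C; i-PrCOCl, −78 °C to rt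
Reagents that add atoms: isobutyryl chloride, CC(C)C(Cl)=O
Why: O-Acylation of the lithium alkoxide of a tertiary allylic alcohol with an acid chloride should give the ester with the stereocenter untouched.

Step 12
Reactants: 17 (3S)-3,7-dimethylocta-1,6-dien-3-yl 2-methylpropanoate
Product: 18 (1S)-1-methylcyclopent-2-en-1-yl 2-methylpropanoate
Conditions: second-generation Grubbs catalyst (2 mol %), CH2Cl2, 40 °C
Reagents that add atoms: none
Why: Ring-closing metathesis of the linalyl 1,6-diene should close the cyclopentene with loss of isobutene and leave the carbinol stereocenter unchanged.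

Step 13
Reactants: 18 (1S)-1-methylcyclopent-2-en-1-yl 2-methylpropanoate
Product: 21 2-methyl-2-[(1R)-3-methylcyclopent-2-en-1-yl]propanoic acid, via silyl ketene acetal 19 (not isolated), via trimethylsilyl ester 20 (not isolated)
Conditions: LDA, THF, −78 °C; Me3SiCl; −78 °C to 60 °C; then 1 M HCl
Reagents that add atoms: none
Why: Ireland–Claisen rearrangement is suprafacial, so the new C–C bond should form on the ring face of the departing C–O bond and the carbinol chirality is relayed to the new 1R ring carbon next to the gem-dimethyl carbon.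

Step 14
Reactants: 21 2-methyl-2-[(1R)-3-methylcyclopent-2-en-1-yl]propanoic acid
Product: 22 2-methyl-2-[(1R)-3-methylcyclopent-2-en-1-yl]pentan-3-one
Conditions: EtLi (2.5 equiv), Et2O, 0 °C to rt; then aq. NH4Cl
Reagents that add atoms: ethyllithium, [Li]CC
Why: Addition of an alkyllithium to the lithium carboxylate gives a stable gem-dialkoxide that should collapse to the ethyl ketone on work-up.

Step 15
Reactants: 22 2-methyl-2-[(1R)-3-methylcyclopent-2-en-1-yl]pentan-3-one
Product: 24 (4R)-2-methyl-4-(2-methyl-3-oxopentan-2-yl)cyclopent-2-en-1-one, via allylic alcohol 23 (not isolated)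
Conditions: SeO2 (0.3 equiv), t-BuOOH, CH2Cl2, rt; then Dess–Martin periodinane, NaHCO3, rt
Reagents that add atoms: tert-butyl hydroperoxide, CC(C)(C)OO
Why: Selenium dioxide allylic oxidation (ene reaction, then [2,3]-shift) should oxygenate the ring CH2 next to the methyl-bearing alkene carbon, and Dess–Martin oxidation of the allylic alcohol gives the enone, which removes the new carbinol center.

Step 16
Reactants: 24 (4R)-2-methyl-4-(2-methyl-3-oxopentan-2-yl)cyclopent-2-en-1-one
Product: 25 2-[(1R,4S)-4-hydroxy-3-methylcyclopent-2-en-1-yl]-2-methylpentan-3-one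
Conditions: NaBH4, CeCl3·7H2O, MeOH, −78 °C
Reagents that add atoms: none
Why: Luche 1,2-reduction of the enone should deliver hydride anti to the bulky C4 substituent and so give the cis allylic alcohol, while the hindered saturated ketone reacts more slowly.

Step 17
Reactants: 25 2-[(1R,4S)-4-hydroxy-3-methylcyclopent-2-en-1-yl]-2-methylpentan-3-one
Product: 27 ethyl 2-[(1R,5R)-2-methyl-5-(2-methyl-3-oxopentan-2-yl)cyclopent-2-en-1-yl]acetate, via mixed ketene acetal 26 (not isolated)
Conditions: MeC(OEt)3, EtCO2H (cat.), xylene, 140 °C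
Reagents that add atoms: triethyl orthoacetate, CCOC(C)(OCC)OCC
Why: Johnson–Claisen rearrangement is suprafacial, so the acetate chain should be delivered to the ring face of the allylic oxygen, cis to the neighbouring side chain.

Step 18
Reactants: 27 ethyl 2-[(1R,5R)-2-methyl-5-(2-methyl-3-oxopentan-2-yl)cyclopent-2-en-1-yl]acetate
Product: 28 ethyl 2-[(1R,2R,5R)-2-hydroxy-2-methyl-5-(2-methyl-3-oxopentan-2-yl)cyclopentyl]acetate
Conditions: Mn(dpm)3 (cat.), PhSiH3, O2, i-PrOH/CH2Cl2, 0 °C; then P(OEt)3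
Reagents that add atoms: dioxygen, O=O
Why: Mukaiyama hydration (hydrogen atom transfer to the trisubstituted alkene) gives a tertiary radical that should be trapped by oxygen on the face anti to the adjacent acetate chain, giving the tertiary alcohol trans to it.

Step 19
Reactants: 28 ethyl 2-[(1R,2R,5R)-2-hydroxy-2-methyl-5-(2-methyl-3-oxopentan-2-yl)cyclopentyl]acetate
Product: 29 (3R,3aR,8aR)-3-hydroxy-3,6,8,8-tetramethyloctahydroazulene-5,7-dione
Conditions: KOt-Bu, THF, 0 °C to rt; then aq. HCl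
Reagents that add atoms: none
Why: Intramolecular Claisen (Dieckmann-type) condensation of the ethyl ketone enolate, the only one the ketone can form, onto the ester should close the seven-membered 1,3-dione, driven by formation of the diketone enolate; C6 stays epimerisable and is not needed.

Step 20
Reactants: 29 (3R,3aR,8aR)-3-hydroxy-3,6,8,8-tetramethyloctahydroazulene-5,7-dione
Product: 30 (3R,3aR,8aR)-3-hydroxy-5-methoxy-3,6,8,8-tetramethyl-2,3,3a,4,8,8a-hexahydroazulen-7(1H)-one
Conditions: MeOH, p-TsOH (cat.), 4 Å sieves, rt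
Reagents that add atoms: methanol, CO
Why: Acid-catalysed, equilibrating enol etherification of a cyclic 1,3-dione should place the methoxy group at the less hindered C5 carbonyl and leave the ketone next to the gem-dimethyl carbon.

Step 21
Reactants: 30 (3R,3aR,8aR)-3-hydroxy-5-methoxy-3,6,8,8-tetramethyl-2,3,3a,4,8,8a-hexahydroazulen-7(1H)-one
Product: 31 (3R,3aR,8aR)-5-methoxy-3,6,8,8-tetramethyl-3-(triethylsilyloxy)-2,3,3a,4,8,8a-hexahydroazulen-7(1H)-one
Conditions: Et3SiOTf, 2,6-lutidine, CH2Cl2, −40 °C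
Reagents that add atoms: triethylsilyl trifluoromethanesulfonate, CC[Si](CC)(CC)OS(=O)(=O)C(F)(F)F
Why: Silylation of the tertiary alcohol removes the only acidic proton before the organolithium step; no stereocenter changes.

Step 22
Reactants: 15 (3R,5aR,6R,7S,9aR)-6-(2-iodoethyl)-2,2,5a,7-tetramethyl-3,7-bis(triethylsilyloxy)decahydro-1-benzoxepine; 31 (3R,3aR,8aR)-5-methoxy-3,6,8,8-tetramethyl-3-(triethylsilyloxy)-2,3,3a,4,8,8a-hexahydroazulen-7(1H)-one
Product: 35 target CNP0397160.1, via alkyllithium 32 (not isolated), via tertiary carbinol 33 (not isolated), via silylated enone 34 (not isolated)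
Conditions: 15, t-BuLi (2.1 equiv), Et2O, −78 °C; then 31, THF, −78 to 0 °C; then 2 M HCl, THF/MeOH, rt
Reagents that add atoms: water, O
Why: Lithium–iodine exchange, 1,2-addition to the vinylogous ester carbonyl and acid-mediated hydrolysis with allylic transposition (Stork–Danheiser sequence) should give the tetrasubstituted enone, and the same acid removes the three silyl ethers; the transient carbinol center becomes sp2.

Compound list
1 | 1,4-dioxaspiro[4.5]dec-6-en-8-one | O=C1C=CC2(CC1)OCCO2 | starting material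
2 | 7-iodo-1,4-dioxaspiro[4.5]dec-6-en-8-one | O=C1C(I)=CC2(CC1)OCCO2 | intermediate
3 | 7-methyl-1,4-dioxaspiro[4.5]dec-6-en-8-one | CC1=CC2(CCC1=O)OCCO2 | intermediate
4 | (6R)-6-ethenyl-7-methyl-8-(trimethylsilyloxy)-1,4-dioxaspiro[4.5]dec-7-ene | C=C[C@@H]1C(C)=C(O[Si](C)(C)C)CCC12OCCO2 | intermediate
5 | acrolein (prop-2-enal) | C=CC=O | starting material
6 | isopropyltriphenylphosphonium iodide | CC(C)[P+](c1ccccc1)(c1ccccc1)c1ccccc1.[I-] | starting material
7 | 3-[(6R,7R)-6-ethenyl-7-methyl-8-oxo-1,4-dioxaspiro[4.5]decan-7-yl]propanal (not isolated) | C=C[C@@H]1[C@@](C)(CCC=O)C(=O)CCC12OCCO2 | intermediate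
8 | (6R,7R)-6-ethenyl-7-methyl-7-(4-methylpent-3-en-1-yl)-1,4-dioxaspiro[4.5]decan-8-one | C=C[C@@H]1[C@@](C)(CCC=C(C)C)C(=O)CCC12OCCO2 | intermediate
9 | (6R,7R,8R)-6-ethenyl-7-methyl-7-(4-methylpent-3-en-1-yl)-1,4-dioxaspiro[4.5]decan-8-ol | C=C[C@@H]1[C@@](C)(CCC=C(C)C)[C@H](O)CCC12OCCO2 | intermediate
10 | (6R,7R,8R)-7-{2-[(2R)-3,3-dimethyloxiran-2-yl]ethyl}-6-ethenyl-7-methyl-1,4-dioxaspiro[4.5]decan-8-ol | C=C[C@@H]1[C@@](C)(CC[C@H]3OC3(C)C)[C@H](O)CCC12OCCO2 | intermediate
11 | ethylene ketal of 12, trans-fused oxepane (not isolated) | C=C[C@@H]1[C@@]3(C)CC[C@@H](O)C(C)(C)O[C@@H]3CCC12OCCO2 | intermediate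
12 | (3R,5aR,6R,9aR)-6-ethenyl-3-hydroxy-2,2,5a-trimethyloctahydro-1-benzoxepin-7(2H)-one | C=C[C@@H]1[C@@]3(C)CC[C@@H](O)C(C)(C)O[C@@H]3CCC1=O | intermediate
13 | (3R,5aR,6R,7S,9aR)-6-ethenyl-2,2,5a,7-tetramethyldecahydro-1-benzoxepine-3,7-diol | C=C[C@@H]2[C@@]3(C)CC[C@@H](O)C(C)(C)O[C@@H]3CC[C@]2(C)O | intermediate
14 | (3R,5aR,6R,7S,9aR)-6-ethenyl-2,2,5a,7-tetramethyl-3,7-bis(triethylsilyloxy)decahydro-1-benzoxepine | C=C[C@@H]2[C@@]3(C)CC[C@@H](O[Si](CC)(CC)CC)C(C)(C)O[C@@H]3CC[C@]2(C)O[Si](CC)(CC)CC | intermediate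
15 | (3R,5aR,6R,7S,9aR)-6-(2-iodoethyl)-2,2,5a,7-tetramethyl-3,7-bis(triethylsilyloxy)decahydro-1-benzoxepine | ICC[C@@H]2[C@@]3(C)CC[C@@H](O[Si](CC)(CC)CC)C(C)(C)O[C@@H]3CC[C@]2(C)O[Si](CC)(CC)CC | intermediate
16 | (S)-linalool, (3S)-3,7-dimethylocta-1,6-dien-3-ol | C=C[C@@](C)(O)CCC=C(C)C | starting material
17 | (3S)-3,7-dimethylocta-1,6-dien-3-yl 2-methylpropanoate | C=C[C@@](C)(OC(=O)C(C)C)CCC=C(C)C | intermediate
18 | (1S)-1-methylcyclopent-2-en-1-yl 2-methylpropanoate | C1=C[C@@](C)(OC(=O)C(C)C)CC1 | intermediate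
19 | trimethylsilyl ketene acetal of 18 (not isolated) | C1=C[C@@](C)(OC(O[Si](C)(C)C)=C(C)C)CC1 | intermediate
20 | trimethylsilyl 2-methyl-2-[(1R)-3-methylcyclopent-2-en-1-yl]propanoate (not isolated) | C[Si](C)(C)OC(=O)C(C)(C)[C@@H]1CCC(C)=C1 | intermediate
21 | 2-methyl-2-[(1R)-3-methylcyclopent-2-en-1-yl]propanoic acid | OC(=O)C(C)(C)[C@@H]1CCC(C)=C1 | intermediate
22 | 2-methyl-2-[(1R)-3-methylcyclopent-2-en-1-yl]pentan-3-one | CCC(=O)C(C)(C)[C@@H]1CCC(C)=C1 | intermediate
23 | 2-[(1R,4R)-4-hydroxy-3-methylcyclopent-2-en-1-yl]-2-methylpentan-3-one, trans alcohol (not isolated) | CCC(=O)C(C)(C)[C@@H]1C[C@@H](O)C(C)=C1 | intermediate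
24 | (4R)-2-methyl-4-(2-methyl-3-oxopentan-2-yl)cyclopent-2-en-1-one | CCC(=O)C(C)(C)[C@@H]1CC(=O)C(C)=C1 | intermediate
25 | 2-[(1R,4S)-4-hydroxy-3-methylcyclopent-2-en-1-yl]-2-methylpentan-3-one, cis alcohol | CCC(=O)C(C)(C)[C@@H]1C[C@H](O)C(C)=C1 | intermediate
26 | 2-[(1R,4S)-4-(1-ethoxyethenyloxy)-3-methylcyclopent-2-en-1-yl]-2-methylpentan-3-one (not isolated) | CCC(=O)C(C)(C)[C@@H]1C[C@H](OC(=C)OCC)C(C)=C1 | intermediate
27 | ethyl 2-[(1R,5R)-2-methyl-5-(2-methyl-3-oxopentan-2-yl)cyclopent-2-en-1-yl]acetate | CCC(=O)C(C)(C)[C@@H]1CC=C(C)[C@@H]1CC(=O)OCC | intermediate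
28 | ethyl 2-[(1R,2R,5R)-2-hydroxy-2-methyl-5-(2-methyl-3-oxopentan-2-yl)cyclopentyl]acetate | CCC(=O)C(C)(C)[C@@H]1CC[C@@](C)(O)[C@@H]1CC(=O)OCC | intermediate
29 | (3R,3aR,8aR)-3-hydroxy-3,6,8,8-tetramethyloctahydroazulene-5,7-dione (C6 epimers) | CC1C(=O)C(C)(C)[C@@H]2CC[C@@](C)(O)[C@@H]2CC1=O | intermediate
30 | (3R,3aR,8aR)-3-hydroxy-5-methoxy-3,6,8,8-tetramethyl-2,3,3a,4,8,8a-hexahydroazulen-7(1H)-one | COC1=C(C)C(=O)C(C)(C)[C@@H]2CC[C@@](C)(O)[C@@H]2C1 | intermediate
31 | (3R,3aR,8aR)-5-methoxy-3,6,8,8-tetramethyl-3-(triethylsilyloxy)-2,3,3a,4,8,8a-hexahydroazulen-7(1H)-one | COC1=C(C)C(=O)C(C)(C)[C@@H]2CC[C@@](C)(O[Si](CC)(CC)CC)[C@@H]2C1 | intermediate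
32 | primary alkyllithium from 15 (not isolated) | [Li]CC[C@@H]2[C@@]3(C)CC[C@@H](O[Si](CC)(CC)CC)C(C)(C)O[C@@H]3CC[C@]2(C)O[Si](CC)(CC)CC | intermediate
33 | tertiary carbinol from addition of 32 to C7 of 31, carbinol center unassigned (not isolated) | COC1=C(C)C(O)(CC[C@@H]2[C@@]3(C)CC[C@@H](O[Si](CC)(CC)CC)C(C)(C)O[C@@H]3CC[C@]2(C)O[Si](CC)(CC)CC)C(C)(C)[C@@H]2CC[C@@](C)(O[Si](CC)(CC)CC)[C@@H]2C1 | intermediate
34 | tris(triethylsilyl) ether of the target (not isolated) | CC1=C(CC[C@@H]2[C@@]3(C)CC[C@@H](O[Si](CC)(CC)CC)C(C)(C)O[C@@H]3CC[C@]2(C)O[Si](CC)(CC)CC)C(C)(C)[C@@H]2CC[C@@](C)(O[Si](CC)(CC)CC)[C@@H]2CC1=O | intermediate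
35 | CNP0397160.1: 2-methyl-3-(2-substituted ethyl) hydroazulenone joined to the (3R,5aR,6R,7S,9aR)-3,7-dihydroxy-2,2,5a,7-tetramethyldecahydro-1-benzoxepin-6-yl unit | CC1=C(CC[C@@H]2[C@@]3(C)CC[C@@H](O)C(C)(C)O[C@@H]3CC[C@]2(C)O)C(C)(C)[C@@H]2CC[C@@](C)(O)[C@@H]2CC1=O | target

Total step count: 22. Longest linear sequence: 12 steps (16 to 35, steps 11 to 22).

Steps most likely to fail

Step 7. The cyclisation may lose regiocontrol: the hydroxyl can open the epoxide at the secondary carbon (6-exo) and give a tetrahydropyran with an exocyclic tertiary alcohol. The fallback sets out from epoxide 10. Et2Al(TMP) should isomerise the trisubstituted epoxide to the secondary allylic alcohol bearing an isopropenyl group F1. Iodoetherification with N-iodosuccinimide then leaves only the Markovnikov 7-exo closure at the 1,1-disubstituted alkene and should give the iodomethyl oxepane F2. Radical deiodination with Bu3SnH/AIBN turns the iodomethyl group into the second methyl group and comes back to the route at ketal 11, which is hydrolysed to 12 as in step 7.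

Step 3. Addition at the β-carbon next to the spiro ketal may be slow, and facial selectivity with a vinyl Grignard reagent may be poor. The fallback sets out from enone 3. Rhodium-catalysed asymmetric 1,4-addition of potassium vinyltrifluoroborate ([Rh(cod)Cl]2, (S)-BINAP, toluene/H2O, 100 °C; Hayashi–Miyaura reaction) should give the vinyl ketone F3 as a mixture of C7 epimers. Equilibrating silylation (Me3SiCl, NaI, Et3N, MeCN) favours the more substituted enol ether and returns to the route at 4.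

Step 22. The 1,2-addition to the hindered, electron-rich vinylogous ester carbonyl may be sluggish, and deprotonation at the γ-position may compete. The fallback sets out from dione 29.
- NaBH4/CeCl3 should reduce the less hindered C5 carbonyl to the hydroxy ketone F4.
- MsCl/Et3N gives the mesylate F5, and DBU eliminates it to the enone F6 (ketone at C7, alkene C5=C6).
- Et3SiOTf/2,6-lutidine gives the silyl ether F7.
- Alkyllithium 32 adds to the more electrophilic enone carbonyl of F7 to give the tertiary allylic alcohol F8.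
- Oxidative transposition with pyridinium chlorochromate (Dauben–Babler) comes back to the route at 34, which is desilylated to 35 by the acid treatment of step 22.

Further compounds
F1 | step 7 | (6R,7R,8R)-6-ethenyl-7-[(3R)-3-hydroxy-4-methylpent-4-en-1-yl]-7-methyl-1,4-dioxaspiro[4.5]decan-8-ol | C=C[C@@H]1[C@@](C)(CC[C@@H](O)C(C)=C)[C@H](O)CCC12OCCO2
F2 | step 7 | 2-iodomethyl analogue of ketal 11 (C2 epimers) | C=C[C@@H]1[C@@]3(C)CC[C@@H](O)C(C)(CI)O[C@@H]3CCC12OCCO2
F3 | step 3 | (6R)-6-ethenyl-7-methyl-1,4-dioxaspiro[4.5]decan-8-one (C7 epimers) | C=C[C@@H]1C(C)C(=O)CCC12OCCO2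
F4 | step 22 | (3R,3aR,8aR)-3,5-dihydroxy-3,6,8,8-tetramethyloctahydroazulen-7(1H)-one (C5, C6 epimers) | CC1C(=O)C(C)(C)[C@@H]2CC[C@@](C)(O)[C@@H]2CC1O
F5 | step 22 | C5 methanesulfonate of F4 | CC1C(=O)C(C)(C)[C@@H]2CC[C@@](C)(O)[C@@H]2CC1OS(C)(=O)=O
F6 | step 22 | (3R,3aR,8aR)-3-hydroxy-3,6,8,8-tetramethyl-2,3,3a,4,8,8a-hexahydroazulen-7(1H)-one | C1=C(C)C(=O)C(C)(C)[C@@H]2CC[C@@](C)(O)[C@@H]2C1
F7 | step 22 | triethylsilyl ether of F6 | C1=C(C)C(=O)C(C)(C)[C@@H]2CC[C@@](C)(O[Si](CC)(CC)CC)[C@@H]2C1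
F8 | step 22 | tertiary allylic alcohol from addition of 32 to C7 of F7 | C1=C(C)C(O)(CC[C@@H]2[C@@]3(C)CC[C@@H](O[Si](CC)(CC)CC)C(C)(C)O[C@@H]3CC[C@]2(C)O[Si](CC)(CC)CC)C(C)(C)[C@@H]2CC[C@@](C)(O[Si](CC)(CC)CC)[C@@H]2C1
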